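**Retrosynthetic overview**
1. Target ⇐ 15,18-diol (acetylate the allylic OH, oxidise the neopentyl CH2OH to CO2H) ⇐ diester after removal of a C3 ketone.
2. Δ1(10) alkene ⇐ Δ1-3-ketone by dienyl acetate/NaBH4 deconjugation; C4 quaternary centre ⇐ axial methylation of a ring A β-keto ester.
3. Ring A (formed last) ⇐ key intermolecular Michael addition of methyl acetoacetate to a ring B enal, then intramolecular aldol condensation.
4. Ring B is taken intact from (R)-carvone: Cu-catalysed MeMgBr 1,4-addition and a Mukaiyama–Michael addition to methyl vinyl ketone set C8 and C9; the isopropenyl group steers C5 and is excised later.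
5. Side chain ⇐ Horner–Wadsworth–Emmons olefination of the methyl ketone delivered by the first Michael addition.

Assumption: halimane numbering (C1–C20) is used for all intermediates; "up" is the face of H-5 in the target (also H-8 and C-11), "down" the face of the three ring methyl groups.

**Step 1**
Reactants: 1 (R)-(−)-carvone
Product: 3 trimethylsilyl enol ether of 2,3-dimethyl-5-isopropenylcyclohexanone (C8 methyl down; isopropenyl up), via bromomagnesium enolate 2 (not isolated)
Conditions: MeMgBr, CuBr·SMe2 (5 mol %), TMSCl, HMPA, THF, −78 °C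
Reagents that add atoms: methylmagnesium bromide C[Mg]Br; chlorotrimethylsilane C[Si](C)(C)Cl
Why: Copper-catalysed conjugate addition delivers the methyl group anti to the isopropenyl group (sets C8), and the regiodefined enolate is trapped on oxygen as the silyl enol ether.

**Step 2**
Reactants: 3 silyl enol ether; 4 methyl vinyl ketone
Product: 5 2,3-dimethyl-2-(3-oxobutyl)-5-isopropenylcyclohexanone (C9 methyl down; oxobutyl up)
Conditions: TiCl4, CH2Cl2, −78 °C; then H2O
Reagents that add atoms: none
Why: Mukaiyama–Michael addition of the tetrasubstituted silyl enol ether to the TiCl4-activated enone forms the C9 quaternary centre, the acceptor approaching anti to the neighbouring C8 methyl group.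

**Step 3**
Reactants: 5 diketone; 6 trimethyl phosphonoacetate
Product: 7 methyl (E)-3-methyl-5-[1,6-dimethyl-2-oxo-4-isopropenylcyclohexyl]pent-2-enoate
Conditions: NaH, THF, 0 °C (anion preformed); then 5, rt → 50 °C; minor Z isomer removed by chromatography
Reagents that add atoms: none
Why: Horner–Wadsworth–Emmons olefination occurs only at the unhindered methyl ketone (the ring ketone is flanked by a quaternary carbon) and favours the E-trisubstituted enoate.

**Step 4**
Reactants: 7 keto enoate
Product: 8 enol triflate (C10–OTf; C5=C10)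
Conditions: Tf2O, 2,6-di-tert-butyl-4-methylpyridine, CH2Cl2, 0 °C → rt
Reagents that add atoms: trifluoromethanesulfonic anhydride O=S(=O)(OS(=O)(=O)C(F)(F)F)C(F)(F)F
Why: Enol triflate formation under non-anionic conditions can only go toward C5 (C9 is quaternary) and leaves the enoate untouched.

**Step 5**
Reactants: 8 enol triflate
Product: 9 ring B enal (CHO on C10; C5=C10)
Conditions: Pd(OAc)2 (5 mol %), dppp, CO (1 atm), Et3SiH, Et3N, DMF, 70 °C
Reagents that add atoms: carbon monoxide [C-]#[O+]
Why: Palladium-catalysed reductive carbonylation (formylation) of the vinyl triflate proceeds by oxidative addition, CO insertion and hydride transfer from the silane.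

**Step 6**
Reactants: 9 ring B enal; 10 methyl acetoacetate
Product: 13 trans-fused bicyclic Δ1-3-keto 18-ester (C4 enolisable), via Michael adduct 11 (not isolated), via aldol ketol 12 (not isolated)
Conditions: NaOMe (1.1 equiv), MeOH, 0 °C → 60 °C; then AcOH
Reagents that add atoms: none
Why: Robinson-type Michael–aldol annulation: the β-keto ester enolate adds 1,4 to the enal anti to the adjacent isopropenyl group (sets C5, H-5 up), the acetyl methyl then condenses with the aldehyde to close ring A, and C10 equilibrates to the trans ring fusion.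

**Step 7**
Reactants: 13 bicyclic β-keto ester
Product: 14 C4-methylated keto ester (C4 methyl down; CO2Me up)
Conditions: MeI, K2CO3, acetone, rt
Reagents that add atoms: iodomethane CI
Why: C-alkylation of the β-keto ester enolate, with MeI entering axially, anti to the axial H-5 of the rigid trans-fused ring (no 1,3-diaxial substituent opposes it), so the ester ends cis to H-5.

**Step 8**
Reactants: 14 methylated keto ester
Product: 16 keto ester without the isopropenyl group (C6 = CH2), via methoxy hydroperoxide 15 (not isolated)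
Conditions: O3 (1 equiv, dye endpoint), MeOH, −78 °C; then FeSO4·7H2O, PhSH, −78 °C → rt
Reagents that add atoms: none
Why: Hydrodealkenylation: the electron-rich 1,1-disubstituted alkene is ozonised much faster than the enone and enoate alkenes; single-electron reduction of the α-methoxy hydroperoxide by divalent iron then triggers β-scission, and the C6 radical takes a hydrogen atom from the thiol.

**Step 9**
Reactants: 16 Δ1-3-ketone
Product: 17 dienyl acetate (C3–OAc; C2=C3 and C1=C10)
Conditions: isopropenyl acetate, TsOH (cat.), reflux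
Reagents that add atoms: isopropenyl acetate CC(=C)OC(C)=O
Why: Acid-catalysed enol acetylation gives the only possible conjugated dienyl acetate, since H-10 is the only γ-hydrogen; this moves unsaturation to C1=C10 and erases the C10 stereocentre.

**Step 10**
Reactants: 17 dienyl acetate
Product: 19 homoallylic C3 alcohol with the C1=C10 alkene (C3 epimers), via deconjugated ketone 18 (not isolated)
Conditions: NaBH4, EtOH–THF, 0 °C → rt
Reagents that add atoms: none
Why: Enol acetate/borohydride deconjugative reduction: cleavage of the acetate gives the dienolate, which protonates at C2, and the resulting β,γ-unsaturated ketone is reduced before it can reconjugate.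

**Step 11**
Reactants: 19 C3 alcohol
Product: 20 C3 O-(imidazol-1-ylthiocarbonyl) derivative
Conditions: 1,1'-thiocarbonyldiimidazole, DMAP (cat.), ClCH2CH2Cl, reflux
Reagents that add atoms: 1,1'-thiocarbonyldiimidazole S=C(n1ccnc1)n1ccnc1
Why: Neutral thioacylation of the hindered secondary alcohol gives the Barton–McCombie precursor without touching the esters.

**Step 12**
Reactants: 20 thiocarbonylimidazolide
Product: 21 dimethyl ent-halima-1(10),13E-diene-15,18-dioate
Conditions: Bu3SnH, AIBN (cat.), toluene, 110 °C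
Reagents that add atoms: none
Why: Barton–McCombie radical deoxygenation removes the C3 oxygen; the secondary radical is quenched by the stannane faster than it can attack the trisubstituted alkene.

**Step 13**
Reactants: 21 diester
Product: 22 ent-halima-1(10),13E-diene-15,18-diol
Conditions: iBu2AlH (5 equiv), CH2Cl2, −78 °C → rt; aqueous work-up
Reagents that add atoms: none
Why: Hydride reduction takes the enoate cleanly (1,2) to the E-allylic alcohol and the hindered C18 ester to the neopentyl alcohol.

**Step 14**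
Reactants: 22 diol
Product: 23 15-acetoxy-ent-halima-1(10),13E-dien-18-ol
Conditions: Ac2O (1.05 equiv), pyridine, CH2Cl2, −20 °C
Reagents that add atoms: acetic anhydride CC(=O)OC(C)=O
Why: Selective acylation: the unhindered primary allylic alcohol is acetylated far faster than the neopentyl C18 alcohol on the quaternary carbon.

**Step 15**
Reactants: 23 mono-acetate
Product: 24 15-acetoxy-ent-halima-1(10),13E-dien-18-al
Conditions: Dess–Martin periodinane, CH2Cl2, 0 °C → rt
Reagents that add atoms: none
Why: Dess–Martin oxidation converts the neopentyl alcohol to the non-enolisable aldehyde under conditions that spare the allylic acetate and both alkenes.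

**Step 16**
Reactants: 24 aldehyde
Product: 25 15-acetoxy-ent-halima-1(10),13E-dien-18-oic acid (target)
Conditions: NaClO2, NaH2PO4, 2-methyl-2-butene, tBuOH–H2O, rt
Reagents that add atoms: sodium chlorite [Na+].[O-]Cl=O
Why: Pinnick oxidation gives the hindered acid, the alkene scavenger removing HOCl before it can attack the two trisubstituted alkenes.

**Compound list**
1 | (R)-(−)-carvone | CC1=CC[C@H](CC1=O)C(C)=C | starting material
2 | bromomagnesium enolate of 2,3-dimethyl-5-isopropenylcyclohexanone (C8 methyl down, isopropenyl up) | CC1=C(O[Mg]Br)C[C@H](C(C)=C)C[C@H]1C | intermediate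
3 | trimethylsilyl enol ether of 2,3-dimethyl-5-isopropenylcyclohexanone (3-methyl trans to 5-isopropenyl) | CC1=C(O[Si](C)(C)C)C[C@H](C(C)=C)C[C@H]1C | intermediate
4 | methyl vinyl ketone (but-3-en-2-one) | CC(=O)C=C | starting material
5 | 2,3-dimethyl-2-(3-oxobutyl)-5-isopropenylcyclohexan-1-one (C9 methyl down, oxobutyl up; C8 methyl down; isopropenyl up) | CC(=O)CC[C@]1(C)C(=O)C[C@H](C(C)=C)C[C@H]1C | intermediate
6 | trimethyl phosphonoacetate | COC(=O)CP(=O)(OC)OC | starting material
7 | methyl (E)-3-methyl-5-[1,6-dimethyl-2-oxo-4-isopropenylcyclohexyl]pent-2-enoate (ring stereo as in 5) | COC(=O)/C=C(\C)CC[C@]1(C)C(=O)C[C@H](C(C)=C)C[C@H]1C | intermediate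
8 | enol triflate of 7 (C10–OTf, C5=C10) | COC(=O)/C=C(\C)CC[C@]1(C)C(OS(=O)(=O)C(F)(F)F)=C[C@H](C(C)=C)C[C@H]1C | intermediate
9 | ring B enal: methyl (E)-5-[2-formyl-1,6-dimethyl-4-isopropenylcyclohex-2-en-1-yl]-3-methylpent-2-enoate | COC(=O)/C=C(\C)CC[C@]1(C)C(C=O)=C[C@H](C(C)=C)C[C@H]1C | intermediate
10 | methyl acetoacetate | CC(=O)CC(=O)OC | starting material
11 | Michael adduct: C5 carries CH(COCH3)CO2Me (down, trans to isopropenyl), C10 carries CHO; C10 and the new CH are epimerisable | COC(=O)/C=C(\C)CC[C@]1(C)C(C=O)[C@@H](C(C(C)=O)C(=O)OC)[C@H](C(C)=C)C[C@H]1C | intermediate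
12 | aldol ketol: trans-fused bicycle with C1–OH, C3 ketone, C4 H/CO2Me (C1 and C4 epimers) | COC(=O)/C=C(\C)CC[C@]1(C)[C@@H]2C(O)CC(=O)C(C(=O)OC)[C@H]2[C@H](C(C)=C)C[C@H]1C | intermediate
13 | trans-fused bicyclic Δ1-3-keto 18-methyl ester (H-5 up, H-10 down, C6 isopropenyl up, C4 enolisable) with the E-enoate side chain on C9 | COC(=O)/C=C(\C)CC[C@]1(C)[C@@H]2C=CC(=O)C(C(=O)OC)[C@H]2[C@H](C(C)=C)C[C@H]1C | intermediate
14 | 13 methylated at C4 (methyl down, CO2Me up) | COC(=O)/C=C(\C)CC[C@]1(C)[C@@H]2C=CC(=O)[C@](C)(C(=O)OC)[C@H]2[C@H](C(C)=C)C[C@H]1C | intermediate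
15 | α-methoxy hydroperoxide from 14 (C6–C(CH3)(OCH3)OOH) | COC(=O)/C=C(\C)CC[C@]1(C)[C@@H]2C=CC(=O)[C@](C)(C(=O)OC)[C@H]2[C@H](C(C)(OC)OO)C[C@H]1C | intermediate
16 | 14 without the isopropenyl group (C6 = CH2) | COC(=O)/C=C(\C)CC[C@]1(C)[C@@H]2C=CC(=O)[C@](C)(C(=O)OC)[C@H]2CC[C@H]1C | intermediate
17 | dienyl acetate (C3–OAc, C2=C3, C1=C10) | COC(=O)/C=C(\C)CC[C@]1(C)C2=CC=C(OC(C)=O)[C@](C)(C(=O)OC)[C@H]2CC[C@H]1C | intermediate
18 | β,γ-unsaturated ketone (C3 ketone, C1=C10) | COC(=O)/C=C(\C)CC[C@]1(C)C2=CCC(=O)[C@](C)(C(=O)OC)[C@H]2CC[C@H]1C | intermediate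
19 | C3 alcohol with C1=C10 (C3 epimers) | COC(=O)/C=C(\C)CC[C@]1(C)C2=CCC(O)[C@](C)(C(=O)OC)[C@H]2CC[C@H]1C | intermediate
20 | C3 O-(imidazol-1-ylthiocarbonyl) derivative of 19 | COC(=O)/C=C(\C)CC[C@]1(C)C2=CCC(OC(=S)n3ccnc3)[C@](C)(C(=O)OC)[C@H]2CC[C@H]1C | intermediate
21 | dimethyl ent-halima-1(10),13E-diene-15,18-dioate | COC(=O)/C=C(\C)CC[C@]1(C)C2=CCC[C@](C)(C(=O)OC)[C@H]2CC[C@H]1C | intermediate
22 | ent-halima-1(10),13E-diene-15,18-diol | OC/C=C(\C)CC[C@]1(C)C2=CCC[C@](C)(CO)[C@H]2CC[C@H]1C | intermediate
23 | 15-acetoxy-ent-halima-1(10),13E-dien-18-ol | CC(=O)OC/C=C(\C)CC[C@]1(C)C2=CCC[C@](C)(CO)[C@H]2CC[C@H]1C | intermediate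
24 | 15-acetoxy-ent-halima-1(10),13E-dien-18-al | CC(=O)OC/C=C(\C)CC[C@]1(C)C2=CCC[C@](C)(C=O)[C@H]2CC[C@H]1C | intermediate
25 | 15-acetoxy-ent-halima-1(10),13E-dien-18-oic acid (CNP0276297.1) | CC(=O)OC/C=C(\C)CC[C@]1(C)C2=CCC[C@](C)(C(=O)O)[C@H]2CC[C@H]1C | target

**Totals**
Total step count: 16. Longest linear sequence: 16 steps, from (R)-carvone 1.

**Steps most likely to fail**

Step 6 (Michael–aldol annulation on the hindered enal; Knoevenagel 1,2-chemistry may win). The fallback sets out from 8 and comes back at 13. Carbonylative Stille coupling of 8 (Pd(PPh3)4, LiCl, CO, Me4Sn, DMF) gives the acetyl enone F5, a better and purely 1,4-reactive acceptor. Dimethyl malonate with NaOMe in refluxing MeOH adds to it to give the malonate Michael adduct F6. This is not isolated but undergoes Claisen condensation in the same flask (acetyl methyl onto one ester) to the bicyclic 1,3-dione ester F7. The C1 oxygen is sulfonylated (Tf2O, Et3N, −78 °C), the C3 carbonyl staying tied up in the chelated β-keto ester, to give the vinylogous triflate F8. Reduction with Pd(OAc)2, PPh3, HCO2H and Bu3N then delivers 13.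

Step 10 (the hindered C3 ketone may be reduced more slowly than the β,γ-enone reconjugates). The fallback sets out from 16 and comes back at 19. KOtBu in tBuOH–THF at 0 °C converts 16 into the potassium dienolate F9. Inverse quench into cold AcOH protonates it kinetically at C2, so that the deconjugated ketone 18 is now isolated. It is reduced at once under non-basic Luche conditions (NaBH4, CeCl3·7H2O, MeOH, −78 °C) to 19.

Step 2 (Lewis acid-promoted formation of the quaternary centre next to an acid-sensitive isopropenyl group). The fallback sets out from 1 and comes back at 5. The bromomagnesium enolate 2, generated as in step 1 but without TMSCl, is alkylated in the same flask with allyl bromide (HMPA) to give the allyl ketone F1, again anti to the C8 methyl group. 9-BBN hydroborates only the monosubstituted alkene, and NaOH/H2O2 gives the primary alcohol F2. Dess–Martin oxidation gives the keto aldehyde F3. MeMgBr at −78 °C adds only to the aldehyde to give the secondary alcohol F4, and a second Dess–Martin oxidation gives 5.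

**Further compounds**
F1 | step 2 | 2-allyl-2,3-dimethyl-5-isopropenylcyclohexan-1-one (allyl up, both methyls down, isopropenyl up) | C=CC[C@]1(C)C(=O)C[C@H](C(C)=C)C[C@H]1C
F2 | step 2 | 2-(3-hydroxypropyl)-2,3-dimethyl-5-isopropenylcyclohexan-1-one | OCCC[C@]1(C)C(=O)C[C@H](C(C)=C)C[C@H]1C
F3 | step 2 | 3-[1,6-dimethyl-2-oxo-4-isopropenylcyclohexyl]propanal | O=CCC[C@]1(C)C(=O)C[C@H](C(C)=C)C[C@H]1C
F4 | step 2 | 2-(3-hydroxybutyl)-2,3-dimethyl-5-isopropenylcyclohexan-1-one (carbinol epimers) | CC(O)CC[C@]1(C)C(=O)C[C@H](C(C)=C)C[C@H]1C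
F5 | step 6 | acetyl enone: methyl (E)-5-[2-acetyl-1,6-dimethyl-4-isopropenylcyclohex-2-en-1-yl]-3-methylpent-2-enoate | COC(=O)/C=C(\C)CC[C@]1(C)C(C(C)=O)=C[C@H](C(C)=C)C[C@H]1C
F6 | step 6 | malonate Michael adduct (C5 carries CH(CO2Me)2 down; C10 carries acetyl, epimerisable) | COC(=O)/C=C(\C)CC[C@]1(C)C(C(C)=O)[C@@H](C(C(=O)OC)C(=O)OC)[C@H](C(C)=C)C[C@H]1C
F7 | step 6 | trans-fused bicyclic 1,3-dione 18-ester (C1 and C3 ketones, C4 H/CO2Me) | COC(=O)/C=C(\C)CC[C@]1(C)[C@@H]2C(=O)CC(=O)C(C(=O)OC)[C@H]2[C@H](C(C)=C)C[C@H]1C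
F8 | step 6 | vinylogous triflate (C1–OTf, C1=C2, C3 ketone) | COC(=O)/C=C(\C)CC[C@]1(C)[C@@H]2C(OS(=O)(=O)C(F)(F)F)=CC(=O)C(C(=O)OC)[C@H]2[C@H](C(C)=C)C[C@H]1C
F9 | step 10 | potassium dienolate of 16 (C3–OK, C2=C3, C1=C10) | COC(=O)/C=C(\C)CC[C@]1(C)C2=CC=C(O[K])[C@](C)(C(=O)OC)[C@H]2CC[C@H]1C
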